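(The earlier runs and the new flask stem from a simulated flask for substances that don't exist; the scatter is artificial.)

A small charge of coupling partner puts a lid on the target. Taking one partner per target as a working assumption, alder's lid stands at 33.0% of the starting material charged, and partner is the likely limiting reagent there.

| flask | starting material | coupling partner | second substrate | temperature | remark | time |
|---|---|---|---|---|---|---|
| west | 0.069 M | 1.3 equiv | 1 equiv | 105 °C | run made earlier |  |
| north | 0.060 M | 1.3 equiv | 1 equiv | 116 °C | run made earlier |  |
| south-east | 0.053 M | 0.80 equiv | 1 equiv | 105 °C | run made earlier |  |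
| alder | 0.080 M | 0.330 equiv | 1.00 equiv | 110 °C |  | 2.5 min |
| oak | 0.053 M | 1.30 equiv | 1.00 equiv | 110 °C |  | 2.5 min |

- west (time / s: target / %, starting material / %): 10.0: 9.0, 85.7; 15.0: 12.5, 80.4; 30.0: 19.0, 67.0; 60.0: 26.4, 50.6; 120: 34.0, 33.4
- north (time / s: target / %, starting material / %): 10.0: 13.2, 78.3; 15.0: 15.1, 71.1; 30.0: 23.7, 53.4; 60.0: 30.1, 37.3; 120: 37.1, 23.4
- south-east (time / s: target / %, starting material / %): 20.0: 7.7, 83.8; 40.0: 12.1, 73.0; 60.0: 14.2, 64.6; 80.0: 17.6, 58.3; 120: 20.0, 49.2

(standard deviation of a reading: 0.5 percentage points)

- where the amount of starting material changes, what is given in equivalents or mol% on it follows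

1. which one finishes higher in amount of target, in percent of the starting material charged ("neither" within 2 percentage points) (alder / oak / neither)
2. amount of target at the end, in percent of the starting material charged, alder
3. amount of target at the end, in percent of the starting material charged, oak

A bench rule follows from the last readings. The west run has turned 26.2% of its charged partner into target at 120 s; this capture, target made per partner charged, reads 25.0% in the south-east run, which has less partner. Multiplying capture by the equivalents gives my own reckoning: 34.0% for oak, and 37.1% with the capture of the hotter north run, so oak should lie near that range. For alder the same rule gives 8.63%.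

The border of the rule lies in a ratio: alder's equivalents of partner are 0.412 of the south-east charge, and second substrate outnumbers partner 3.03 to one. No run reads capture there, so alder's figure is an extrapolation. Alder's lid of 33.0% and oak's reckoned 34.0% lie within the margin of 2 percentage points, so the lid does not separate the flasks; the order in this reckoning rests on the extrapolated 8.63% for alder.

The forecast names oak, with 18% for alder and 35% for oak, holding that “Selectivity to target falls with less partner”. Its alder figure is higher than the reckoning here.

Alder gives 10.6% and oak 34.7%, so oak finishes higher.

    starting material + coupling partner → target (k = 0.167 M⁻¹ s⁻¹, Ea = 71.0 kJ mol⁻¹)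
    second substrate + coupling partner → second product (k = 0.181 M⁻¹ s⁻¹, Ea = 56.0 kJ mol⁻¹)
    starting material + second substrate → cross product (k = 0.113 M⁻¹ s⁻¹, Ea = 68.0 kJ mol⁻¹)
    target ⇌ isomer of the product (K = 0.370, k = 0.0169 s⁻¹, Ea = 99.0 kJ mol⁻¹, ΔH = 15.0 kJ mol⁻¹)
    (constants at 110 °C)

At 2.50 min, alder keeps 9.22% of its partner charge, and cross product stands at 47.9%. Alder's capture comes to 32.2%, higher than the 26.2% carried from the west run, while oak's is 26.7%. The neighbour of alder with 0.560 equiv of partner is reckoned by the west capture at 14.7%, and that flask gives 17.8%.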